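**Plan**

1. Retrosynthetic cuts: the three CH2OH groups and the phenol go back to three esters and an aryl pivalate; the aryl–CH2 bond of the propanol chain goes back to an aryl bromide; then, first for the inner and next for the outer dihydrobenzofuran, the bonds C3–C3a and C2–aryl are cut.
2. Enabling feature: in each dihydrofuran ring C3 carries both the benzo carbon C3a and an exocyclic one-carbon group (CH2OH). These two carbons are C4a and C4 of a flavanone, so each five-membered O1–C2–C3–C3a–C7a ring is a six-membered O1–C2–C3–C4–C4a–C8a pyranone from which C4 is pushed out of the ring by a 1,2-shift of C4a to C3.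
3. Forward order: one 6-bromo-8-methoxychromone is used twice. Aryl addition gives the outer flavanone, ring contraction gives the outer dihydrobenzofuran ester, and Br→B(OH)2 makes it the aryl donor for a second chromone molecule. A second contraction gives the inner ring, the last bromide takes the three-carbon chain, and one hydride step finishes.
4. Stereochemistry: both C2 centres (R) come from catalyst-controlled Pd(II)/PyOX conjugate additions; both C3 centres come from the stereospecific, trans-selective 1,2-aryl shift. The (3R) esters become (3S) alcohols by CIP ranking only.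

Key step: step 5

Assumption: (S)-t-BuPyOX is taken to deliver the aryl group to the chromone face that gives the (2R)-flavanone, by analogy with its sense on cyclic enones; if the sense proves opposite, (R)-t-BuPyOX is used in steps 4 and 7 and nothing else changes.

**Route**

Step 1
Reactants: 1 5'-bromo-2'-hydroxy-3'-methoxyacetophenone
Product: 3 6-bromo-8-methoxy-4H-chromen-4-one, via enaminone 2 (not isolated)
Conditions: Me2NCH(OMe)2, toluene, 100 °C; then conc. HCl, CH2Cl2, rt
Reagents that add atoms: N,N-dimethylformamide dimethyl acetal, COC(OC)N(C)C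
Why: Condensation of the methyl ketone with the amide acetal gives the enaminone, and acid then induces addition of the phenol oxygen to the β-carbon with loss of dimethylamine (chromone synthesis via an enaminone, addition–elimination).

Step 2
Reactants: 4 4-bromo-2-methoxyphenol
Product: 5 4-bromo-2-methoxyphenyl pivalate
Conditions: PivCl, Et3N, DMAP (cat.), CH2Cl2, 0 °C → rt
Reagents that add atoms: pivaloyl chloride, CC(C)(C)C(=O)Cl
Why: DMAP-catalysed acylation of the phenol; the pivalate is chosen because it makes this ring electron-poor for step 5, survives acid and weak base, and is cleaved by LiAlH4 in step 10.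

Step 3
Reactants: 5 4-bromo-2-methoxyphenyl pivalate
Product: 6 [3-methoxy-4-(pivaloyloxy)phenyl]boronic acid
Conditions: B2(OH)4, XPhos Pd G2 (2 mol %), XPhos, KOAc, EtOH, 80 °C; dilute acid work-up
Reagents that add atoms: tetrahydroxydiboron, OB(O)B(O)O
Why: Pd-catalysed Miyaura-type borylation of the aryl bromide with tetrahydroxydiboron gives the boronic acid directly, and Pd/XPhos does not activate the aryl pivalate C–O bond.

Step 4
Reactants: 3 6-bromo-8-methoxy-4H-chromen-4-one; 6 [3-methoxy-4-(pivaloyloxy)phenyl]boronic acid (1.5–2 equiv)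
Product: 7 4-[(2R)-6-bromo-8-methoxy-4-oxo-3,4-dihydro-2H-chromen-2-yl]-2-methoxyphenyl pivalate
Conditions: Pd(OCOCF3)2 (5 mol %), (S)-t-BuPyOX (6 mol %), NH4PF6 (30 mol %), H2O (5 equiv), ClCH2CH2Cl, 60 °C
Reagents that add atoms: none
Why: Enantioselective Pd(II)-catalysed conjugate addition of an arylboronic acid to a chromone (transmetalation, aryl insertion at C2, protonolysis of the Pd enolate by water), in which the PyOX ligand sets C2 as R, the base-free medium avoids retro-oxa-Michael opening of the flavanone, and the C–Br bond is inert because no Pd(0) is involved.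

Step 5
Reactants: 7 4-[(2R)-6-bromo-8-methoxy-4-oxo-3,4-dihydro-2H-chromen-2-yl]-2-methoxyphenyl pivalate
Product: 9 methyl (2R,3R)-5-bromo-7-methoxy-2-[3-methoxy-4-(pivaloyloxy)phenyl]-2,3-dihydro-1-benzofuran-3-carboxylate, via enol ether 8 (not isolated)
Conditions: PhI(OAc)2 (1.2 equiv), HC(OMe)3, conc. H2SO4 (cat.), 0 °C → rt; aq. NaHCO3 work-up
Reagents that add atoms: trimethyl orthoformate, COC(OC)OC; water (work-up), O
Why: Acid and HC(OMe)3 convert the C4 ketone into its dimethyl ketal/methyl enol ether 8, whose C3 is attacked by the iodine(III) electrophile anti to the equatorial C2 aryl group; the equatorial C3–I(III) bond then lies antiperiplanar to the ring bond C4–C4a, so loss of PhI is assisted by a 1,2-shift of the benzo carbon C4a from C4 to C3, and the dimethoxycarbenium ion left at C4 collapses to the methyl ester on work-up. This is the known oxidative ring contraction of flavanones to methyl trans-2-aryl-2,3-dihydrobenzofuran-3-carboxylates by iodine(III) or thallium(III) in trimethyl orthoformate, the cyclic counterpart of the oxidative 1,2-aryl shift of aryl alkyl ketones to arylacetates. The five-membered O1–C2–C3–C3a–C7a ring is closed by the new C3–C3a bond through a bridged phenonium ion (3-exo-tet attack of the ipso carbon on C3, then cleavage of C4–C4a), so the six-membered pyranone is contracted and C4 leaves the ring as the carboxylate carbon. C2 is not touched and keeps the R configuration from step 4; the new centre C3 is set by the stereospecific shift with inversion at C3 (iodane trans to the aryl group, aryl carbon entering from the opposite side), which places CO2Me trans to the C2 aryl group, (2R,3R), also the thermodynamically preferred isomer. The step needs migration of C4a and neither migration of the C2 aryl group (isoflavone) nor loss of H-2 (flavone); this is secured by the ring oxygen O1 ortho to the migrating carbon, by the two methoxy groups at C4 that push the shift, and by the pivaloyloxy group, which makes the C2 aryl ring a poor migrating group and resistant to iodine(III) oxidation.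

Step 6
Reactants: 9 methyl (2R,3R)-5-bromo-7-methoxy-2-[3-methoxy-4-(pivaloyloxy)phenyl]-2,3-dihydro-1-benzofuran-3-carboxylate
Product: 10 [(2R,3R)-7-methoxy-3-(methoxycarbonyl)-2-[3-methoxy-4-(pivaloyloxy)phenyl]-2,3-dihydro-1-benzofuran-5-yl]boronic acid
Conditions: B2(OH)4, XPhos Pd G2 (2 mol %), XPhos, KOAc, MeOH, 60 °C; dilute acid work-up
Reagents that add atoms: tetrahydroxydiboron, OB(O)B(O)O
Why: The same Pd-catalysed Miyaura-type borylation as in step 3, in which KOAc is too weak a base to epimerise C3 or open the ring by β-elimination and methanol makes any ester exchange degenerate.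

Step 7
Reactants: 3 6-bromo-8-methoxy-4H-chromen-4-one (2 equiv); 10 [(2R,3R)-7-methoxy-3-(methoxycarbonyl)-2-[3-methoxy-4-(pivaloyloxy)phenyl]-2,3-dihydro-1-benzofuran-5-yl]boronic acid
Product: 11 methyl (2R,3R)-5-[(2R)-6-bromo-8-methoxy-4-oxo-3,4-dihydro-2H-chromen-2-yl]-7-methoxy-2-[3-methoxy-4-(pivaloyloxy)phenyl]-2,3-dihydro-1-benzofuran-3-carboxylate
Conditions: Pd(OCOCF3)2 (10 mol %), (S)-t-BuPyOX (12 mol %), NH4PF6, H2O (5 equiv), ClCH2CH2Cl, 60 °C
Reagents that add atoms: none
Why: The same Pd(II)/PyOX conjugate addition as in step 4, with 10 as the limiting aryl donor; the catalyst sets the new flavanone C2 as R independently of the remote centres, and the esters and the C–Br bond survive the neutral medium.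

Step 8
Reactants: 11 methyl (2R,3R)-5-[(2R)-6-bromo-8-methoxy-4-oxo-3,4-dihydro-2H-chromen-2-yl]-7-methoxy-2-[3-methoxy-4-(pivaloyloxy)phenyl]-2,3-dihydro-1-benzofuran-3-carboxylate
Product: 13 methyl (2R,3R)-5-bromo-7-methoxy-2-[(2R,3R)-7-methoxy-3-(methoxycarbonyl)-2-[3-methoxy-4-(pivaloyloxy)phenyl]-2,3-dihydro-1-benzofuran-5-yl]-2,3-dihydro-1-benzofuran-3-carboxylate, via enol ether 12 (not isolated)
Conditions: PhI(OAc)2 (1.2 equiv), HC(OMe)3, conc. H2SO4 (cat.), 0 °C → rt; aq. NaHCO3 work-up
Reagents that add atoms: trimethyl orthoformate, COC(OC)OC; water (work-up), O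
Why: Second iodine(III) ring contraction of a flavanone by the same ketalisation, C3 iodination and antiperiplanar 1,2-shift of C4a as in step 5, which should give the inner trans-(2R,3R) ester while the existing ester, pivalate, aryl bromide and dihydrobenzofuran tolerate cold acidic orthoformate.

Step 9
Reactants: 13 methyl (2R,3R)-5-bromo-7-methoxy-2-[(2R,3R)-7-methoxy-3-(methoxycarbonyl)-2-[3-methoxy-4-(pivaloyloxy)phenyl]-2,3-dihydro-1-benzofuran-5-yl]-2,3-dihydro-1-benzofuran-3-carboxylate
Product: 14 methyl (2R,3R)-5-(3-ethoxy-3-oxopropyl)-7-methoxy-2-[(2R,3R)-7-methoxy-3-(methoxycarbonyl)-2-[3-methoxy-4-(pivaloyloxy)phenyl]-2,3-dihydro-1-benzofuran-5-yl]-2,3-dihydro-1-benzofuran-3-carboxylate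
Conditions: BrZnCH2CH2CO2Et (0.5 M in THF, 3 equiv), Pd(OAc)2 (5 mol %), SPhos (10 mol %), THF, 50 °C
Reagents that add atoms: (3-ethoxy-3-oxopropyl)zinc bromide, CCOC(=O)CC[Zn]Br
Why: Negishi coupling of the aryl bromide with a primary alkylzinc homoenolate, a non-basic reagent that leaves the esters, the pivalate and the C3 centres untouched, while the biaryl phosphine suppresses β-hydride elimination.

Step 10
Reactants: 14 methyl (2R,3R)-5-(3-ethoxy-3-oxopropyl)-7-methoxy-2-[(2R,3R)-7-methoxy-3-(methoxycarbonyl)-2-[3-methoxy-4-(pivaloyloxy)phenyl]-2,3-dihydro-1-benzofuran-5-yl]-2,3-dihydro-1-benzofuran-3-carboxylate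
Product: 15 4-[(2R,3S)-3-(hydroxymethyl)-5-[(2R,3S)-3-(hydroxymethyl)-5-(3-hydroxypropyl)-7-methoxy-2,3-dihydro-1-benzofuran-2-yl]-7-methoxy-2,3-dihydro-1-benzofuran-2-yl]-2-methoxyphenol (CNP0599161.1)
Conditions: LiAlH4 (excess), THF, −20 → 0 °C; Rochelle salt work-up
Reagents that add atoms: none
Why: Hydride reduction of the two methyl esters and the ethyl ester to primary alcohols with cleavage of the aryl pivalate in the same operation; at low temperature hydride addition is faster than enolisation, so C2 and C3 should keep their configuration.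

**Compound list**

1 | 1-(5-bromo-2-hydroxy-3-methoxyphenyl)ethan-1-one (5'-bromo-2'-hydroxy-3'-methoxyacetophenone) | CC(=O)c1cc(Br)cc(OC)c1O | starting material
2 | (E)-1-(5-bromo-2-hydroxy-3-methoxyphenyl)-3-(dimethylamino)prop-2-en-1-one | CN(C)/C=C/C(=O)c1cc(Br)cc(OC)c1O | intermediate
3 | 6-bromo-8-methoxy-4H-chromen-4-one | COc1cc(Br)cc2c(=O)ccoc12 | intermediate
4 | 4-bromo-2-methoxyphenol | COc1cc(Br)ccc1O | starting material
5 | 4-bromo-2-methoxyphenyl pivalate | COc1cc(Br)ccc1OC(=O)C(C)(C)C | intermediate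
6 | [3-methoxy-4-(pivaloyloxy)phenyl]boronic acid | COc1cc(B(O)O)ccc1OC(=O)C(C)(C)C | intermediate
7 | 4-[(2R)-6-bromo-8-methoxy-4-oxo-3,4-dihydro-2H-chromen-2-yl]-2-methoxyphenyl pivalate | COc1cc([C@@H]2Oc3c(OC)cc(Br)cc3C(=O)C2)ccc1OC(=O)C(C)(C)C | intermediate
8 | 4-[(2R)-6-bromo-4,8-dimethoxy-2H-chromen-2-yl]-2-methoxyphenyl pivalate | COc1cc([C@@H]2Oc3c(OC)cc(Br)cc3C(OC)=C2)ccc1OC(=O)C(C)(C)C | intermediate
9 | methyl (2R,3R)-5-bromo-7-methoxy-2-[3-methoxy-4-(pivaloyloxy)phenyl]-2,3-dihydro-1-benzofuran-3-carboxylate (2,3-trans) | COc1cc([C@@H]2Oc3c(OC)cc(Br)cc3[C@H]2C(=O)OC)ccc1OC(=O)C(C)(C)C | intermediate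
10 | [(2R,3R)-7-methoxy-3-(methoxycarbonyl)-2-[3-methoxy-4-(pivaloyloxy)phenyl]-2,3-dihydro-1-benzofuran-5-yl]boronic acid | COc1cc([C@@H]2Oc3c(OC)cc(B(O)O)cc3[C@H]2C(=O)OC)ccc1OC(=O)C(C)(C)C | intermediate
11 | methyl (2R,3R)-5-[(2R)-6-bromo-8-methoxy-4-oxo-3,4-dihydro-2H-chromen-2-yl]-7-methoxy-2-[3-methoxy-4-(pivaloyloxy)phenyl]-2,3-dihydro-1-benzofuran-3-carboxylate | COc1cc([C@@H]2Oc3c(OC)cc([C@@H]4Oc5c(OC)cc(Br)cc5C(=O)C4)cc3[C@H]2C(=O)OC)ccc1OC(=O)C(C)(C)C | intermediate
12 | methyl (2R,3R)-5-[(2R)-6-bromo-4,8-dimethoxy-2H-chromen-2-yl]-7-methoxy-2-[3-methoxy-4-(pivaloyloxy)phenyl]-2,3-dihydro-1-benzofuran-3-carboxylate | COc1cc([C@@H]2Oc3c(OC)cc([C@@H]4Oc5c(OC)cc(Br)cc5C(OC)=C4)cc3[C@H]2C(=O)OC)ccc1OC(=O)C(C)(C)C | intermediate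
13 | methyl (2R,3R)-5-bromo-7-methoxy-2-[(2R,3R)-7-methoxy-3-(methoxycarbonyl)-2-[3-methoxy-4-(pivaloyloxy)phenyl]-2,3-dihydro-1-benzofuran-5-yl]-2,3-dihydro-1-benzofuran-3-carboxylate | COc1cc([C@@H]2Oc3c(OC)cc([C@@H]4Oc5c(OC)cc(Br)cc5[C@H]4C(=O)OC)cc3[C@H]2C(=O)OC)ccc1OC(=O)C(C)(C)C | intermediate
14 | methyl (2R,3R)-5-(3-ethoxy-3-oxopropyl)-7-methoxy-2-[(2R,3R)-7-methoxy-3-(methoxycarbonyl)-2-[3-methoxy-4-(pivaloyloxy)phenyl]-2,3-dihydro-1-benzofuran-5-yl]-2,3-dihydro-1-benzofuran-3-carboxylate | COc1cc([C@@H]2Oc3c(OC)cc([C@@H]4Oc5c(OC)cc(CCC(=O)OCC)cc5[C@H]4C(=O)OC)cc3[C@H]2C(=O)OC)ccc1OC(=O)C(C)(C)C | intermediate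
15 | 4-[(2R,3S)-3-(hydroxymethyl)-5-[(2R,3S)-3-(hydroxymethyl)-5-(3-hydroxypropyl)-7-methoxy-2,3-dihydro-1-benzofuran-2-yl]-7-methoxy-2,3-dihydro-1-benzofuran-2-yl]-2-methoxyphenol (CNP0599161.1) | COc1cc([C@@H]2Oc3c(OC)cc([C@@H]4Oc5c(OC)cc(CCCO)cc5[C@H]4CO)cc3[C@H]2CO)ccc1O | target

**Summary**

Total step count: 10. Longest linear sequence: 9 steps (steps 2 to 10, from 4 to 15); step 1 supplies chromone 3, which enters twice.

Steps most likely to fail:

1. Step 8. The benzofuranyl group on C2 of 11 carries a para oxygen, so it may compete as the migrating group (2→3 aryl shift towards an isoflavone) or assist acid ionisation of the C2–O bond, and the dialkoxyarene may be oxidised by iodine(III). The fallback replaces the oxidative, acidic contraction by a nitrogen-extrusion contraction and sets out from 11. Heating with Me2NCH(OMe)2 (toluene, 90 °C) should give the 3-(dimethylaminomethylidene) ketone F1. Diazo transfer with TsN3 (MeCN, rt) should then give the 3-diazo ketone F2. Irradiation (365 nm, MeOH) should trigger a Wolff rearrangement in which the same aryl carbon C4a shifts to C3 and the ketene is trapped by methanol. This should give 13 together with its inner cis C3-epimer F3, which catalytic DBU in toluene should equilibrate to the trans ester. The route is rejoined at 13.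

2. Step 5. Iodination cis to the aryl group followed by anti elimination of H-2 (dehydrogenation to the flavone, with loss of the C2 centre) may outrun the 1,2-shift, and reversible acid-induced ring opening may erode the enantiomeric purity. The fallback is the same nitrogen-extrusion contraction and sets out from 7. Me2NCH(OMe)2 should give the 3-(dimethylaminomethylidene) ketone F4, and TsN3 should give the 3-diazo ketone F5. Photochemical Wolff rearrangement in MeOH should give 9 together with its cis C3-epimer F6, which catalytic DBU should convert into 9. The route is rejoined at 9.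

3. Step 7. Facial control by the catalyst may be incomplete in a donor that already carries two stereocentres, and slow insertion into the chromone may leave the valuable boronic acid to protodeboronate. The fallback gives up catalyst control and sets out from 3 and 10. A more active achiral catalyst (Pd(OCOCF3)2, 2,2'-bipyridine, same medium) should give 11 together with its flavanone C2-epimer F7. The two are diastereomers and should be separable by chromatography. The unwanted epimer is recycled with NaOAc in MeOH at 60 °C, which re-equilibrates C2 by reversible ring opening to the 2'-hydroxychalcone F8. The route is rejoined at 11.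

Further compounds

F1 | step 8 | methyl (2R,3R)-5-[(2S)-6-bromo-3-[(dimethylamino)methylidene]-8-methoxy-4-oxo-3,4-dihydro-2H-chromen-2-yl]-7-methoxy-2-[3-methoxy-4-(pivaloyloxy)phenyl]-2,3-dihydro-1-benzofuran-3-carboxylate (geometry at the chromanone C2 as in 11; descriptor changes by CIP ranking) | COc1cc([C@@H]2Oc3c(OC)cc([C@@H]4Oc5c(OC)cc(Br)cc5C(=O)C4=CN(C)C)cc3[C@H]2C(=O)OC)ccc1OC(=O)C(C)(C)C
F2 | step 8 | methyl (2R,3R)-5-[(2S)-6-bromo-3-diazo-8-methoxy-4-oxo-3,4-dihydro-2H-chromen-2-yl]-7-methoxy-2-[3-methoxy-4-(pivaloyloxy)phenyl]-2,3-dihydro-1-benzofuran-3-carboxylate (geometry at the chromanone C2 as in 11) | COc1cc([C@@H]2Oc3c(OC)cc([C@@H]4Oc5c(OC)cc(Br)cc5C(=O)C4=[N+]=[N-])cc3[C@H]2C(=O)OC)ccc1OC(=O)C(C)(C)C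
F3 | step 8 | methyl (2R,3S)-5-bromo-7-methoxy-2-[(2R,3R)-7-methoxy-3-(methoxycarbonyl)-2-[3-methoxy-4-(pivaloyloxy)phenyl]-2,3-dihydro-1-benzofuran-5-yl]-2,3-dihydro-1-benzofuran-3-carboxylate (inner ring 2,3-cis) | COc1cc([C@@H]2Oc3c(OC)cc([C@@H]4Oc5c(OC)cc(Br)cc5[C@@H]4C(=O)OC)cc3[C@H]2C(=O)OC)ccc1OC(=O)C(C)(C)C
F4 | step 5 | 4-[(2S)-6-bromo-3-[(dimethylamino)methylidene]-8-methoxy-4-oxo-3,4-dihydro-2H-chromen-2-yl]-2-methoxyphenyl pivalate (geometry at C2 as in 7; descriptor changes by CIP ranking) | COc1cc([C@@H]2Oc3c(OC)cc(Br)cc3C(=O)C2=CN(C)C)ccc1OC(=O)C(C)(C)C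
F5 | step 5 | 4-[(2S)-6-bromo-3-diazo-8-methoxy-4-oxo-3,4-dihydro-2H-chromen-2-yl]-2-methoxyphenyl pivalate (geometry at C2 as in 7) | COc1cc([C@@H]2Oc3c(OC)cc(Br)cc3C(=O)C2=[N+]=[N-])ccc1OC(=O)C(C)(C)C
F6 | step 5 | methyl (2R,3S)-5-bromo-7-methoxy-2-[3-methoxy-4-(pivaloyloxy)phenyl]-2,3-dihydro-1-benzofuran-3-carboxylate (2,3-cis) | COc1cc([C@@H]2Oc3c(OC)cc(Br)cc3[C@@H]2C(=O)OC)ccc1OC(=O)C(C)(C)C
F7 | step 7 | methyl (2R,3R)-5-[(2S)-6-bromo-8-methoxy-4-oxo-3,4-dihydro-2H-chromen-2-yl]-7-methoxy-2-[3-methoxy-4-(pivaloyloxy)phenyl]-2,3-dihydro-1-benzofuran-3-carboxylate | COc1cc([C@@H]2Oc3c(OC)cc([C@H]4Oc5c(OC)cc(Br)cc5C(=O)C4)cc3[C@H]2C(=O)OC)ccc1OC(=O)C(C)(C)C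
F8 | step 7 | methyl (2R,3R)-5-[(E)-3-(5-bromo-2-hydroxy-3-methoxyphenyl)-3-oxoprop-1-en-1-yl]-7-methoxy-2-[3-methoxy-4-(pivaloyloxy)phenyl]-2,3-dihydro-1-benzofuran-3-carboxylate | COc1cc([C@@H]2Oc3c(OC)cc(/C=C/C(=O)c4cc(Br)cc(OC)c4O)cc3[C@H]2C(=O)OC)ccc1OC(=O)C(C)(C)C
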